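The cyclohexane ring B (C1, C9a, C9, C10, C11, C12) is cut at C1–C12 and C9–C10, which separates a pyrrolo[1,2-a]azepine from an eight-carbon keto acid. The key step exploits the pyrrole that flanks ring B: protonation of a C8=C9 alkene gives a vinylogous iminium electrophilic at C9, while β-carbon C1 stays nucleophilic. In one operation a chiral Brønsted acid joins this vinylpyrrole to 5-hydroxy-3-methyl-5-propylbutenolide, the lactol of a (Z)-4-oxo-2-enoic acid: its C10 enol adds to C9, then C1 adds to butenolide C12, a formal (3+3) annulation. C10 and C12 settle equatorial, C13 is protonated from the convex face, and ketone reduction closes the lactone.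

Key step: step 4

Remark: atoms carry the usual Stemona labels, which coincide with pyrrolo[1,2-a]azepine locants (pyrrole C1, C2, C3, N4, C9a; azepane C5 to C9; ring B C9 to C12; ring lactone C13, C14; ethyl C16, C17; side lactone C18 to C21); 5-bromo-1H-pyrrole-2-carbaldehyde and (S)-methylsuccinic anhydride are taken as purchasable.

Step 1
Reactants: 1 5-bromo-1H-pyrrole-2-carbaldehyde; 2 (4-bromobutyl)triphenylphosphonium bromide
Product: 4 3-bromo-6,7-dihydro-5H-pyrrolo[1,2-a]azepine, via N-alkylated phosphonium bromide 3 (not isolated)
Conditions: NaH, DMF, 0 °C, then 2, 60 °C; then KOtBu, THF, 0 to 23 °C, high dilution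
Reagents that add atoms: none
Why: SN2 N-alkylation of the pyrrolide by the primary bromide followed by intramolecular Wittig olefination of the aldehyde closes the seven-membered ring with a necessarily Z C8=C9 alkene and no stereocentre; the ylide base is added only after N-alkylation so that the salt cannot cyclise to a cyclobutylphosphonium ion.

Step 2
Reactants: 4 3-bromo-6,7-dihydro-5H-pyrrolo[1,2-a]azepine; 5 (S)-methylsuccinic anhydride
Product: 7 (2S)-4-(6,7-dihydro-5H-pyrrolo[1,2-a]azepin-3-yl)-2-methyl-4-oxobutanoic acid, via 3-lithio-6,7-dihydro-5H-pyrrolo[1,2-a]azepine 6 (not isolated)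
Conditions: t-BuLi (2 equiv), THF, −78 °C; then cannula into 5 (1.5 equiv), THF, −78 °C; 1 M HCl
Reagents that add atoms: none
Why: Bromine–lithium exchange at α-carbon C3 and acylation of the aryllithium by the cyclic anhydride at its less hindered carbonyl (the CH2–C=O) give the γ-keto acid with the C20 (S) centre carried unchanged from the chiral pool; the C3 acyl group also blocks the free α-position and moderates the pyrrole for step 4.

Step 3
Reactants: 8 citraconic anhydride; 9 propylmagnesium bromide
Product: 10 rac-5-hydroxy-3-methyl-5-propylfuran-2(5H)-one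
Conditions: 9 (1.0 equiv) added to 8, THF, −78 °C; 1 M HCl
Reagents that add atoms: none
Why: Mono-addition of the Grignard reagent to the anhydride carbonyl that is not flanked by the methyl-bearing carbon (the site expected for bulky nucleophiles) gives the (Z)-4-oxo-2-enoic acid, which closes to the lactol; C11 is a dynamic hemiketal centre, so no stereocontrol is needed.

Step 4
Reactants: 7 (2S)-4-(6,7-dihydro-5H-pyrrolo[1,2-a]azepin-3-yl)-2-methyl-4-oxobutanoic acid; 10 rac-5-hydroxy-3-methyl-5-propylfuran-2(5H)-one
Product: 13 (9R,10R,12S,13S,20S)-11-oxo diacid, via C9-alkylated hydroxybutenolide 11 (not isolated), via 11-hydroxy lactone 12 (not isolated)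
Conditions: 3,3′-bis(2,4,6-triisopropylphenyl)-1,1′-binaphthyl-2,2′-diyl N-triflyl phosphoramide (10 mol%, the enantiomer that leads to the 9R series), 10 (2 equiv), PhCl, 50 °C
Reagents that add atoms: none
Why: Proposed new method: the acid protonates C8 of vinylpyrrole 7 to give the C9 azafulvenium (vinylogous iminium) as a contact ion pair; the C10 enol of the ring-opened (Z)-4-oxo-2-enoic acid form of 10, generated by the same acid, adds to C9 to give 11, whose hydroxybutenolide is then attacked at its β-carbon C12 by pyrrole C1, and protonation of the lactone enol followed by opening of lactol 12 gives 13. The closest known reaction types are chiral phosphoric acid (3+3) annulations of 2-indolyl and 2-pyrrolyl carbinols, acid-catalysed Markovnikov hydroalkylation of vinylarenes by enols, and intramolecular Friedel–Crafts conjugate additions of pyrroles. Ring B closes in a 6-exo-trig mode (C1 onto C12 of the tethered butenolide); attack by C2 or at the ketal carbon C11 would need a seven- or five-membered ring, and the acid should be too weak to ionise the lactol. C9 is set by the chiral anion, which covers one face of the planar cation; C10 (α to the C11 ketone) equilibrates to the equatorial position trans to C8; C12 is delivered cis to C10 across the butenolide by the tether and ends equatorial; C13 is protonated on the convex face of the cis-fused lactone enol, syn to H12. The step needs C- over O-alkylation of 10 (the O-alkylated pseudo-ester re-ionises and returns) and cross- over self-coupling of 7, which the C3 acyl group secures by blocking the free α-position and lowering the nucleophilicity of the ring.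

Step 5
Reactants: 13 (9R,10R,12S,13S,20S)-11-oxo diacid
Product: 15 (9R,10R,11R,12S,13S,20S)-lactone keto acid, via axial 11-hydroxy diacid 14 (not isolated)
Conditions: LiBH(s-Bu)3 (3.5 equiv), THF, −78 °C; then 1 M HCl, 23 °C
Reagents that add atoms: none
Why: Selectride reduction: the bulky borohydride should attack the C11 ketone, flanked by two equatorial substituents, along the equatorial trajectory to give the axial alkoxide cis to the C10 ethyl group and the C12 side chain (C11 R), which closes the cis-fused γ-lactone on acidification; the C18 ketone is a vinylogous amide and should not react at −78 °C.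

Step 6
Reactants: 15 (9R,10R,11R,12S,13S,20S)-lactone keto acid
Product: 17 bisdehydroneotuberostemonine, via (18S)-hydroxy acid 16 (not isolated)
Conditions: RuCl(p-cymene)[(S,S)-TsDPEN] (2 mol%), HCO2Na, H2O/MeOH, 40 °C; then EDC·HCl, CH2Cl2, 0 °C
Reagents that add atoms: none
Why: Asymmetric transfer hydrogenation of the aryl ketone (Noyori type) sets C18 by catalyst control, the (S,S)-ligand being expected to give the (S)-carbinol through aryl/alkyl discrimination, and carbodiimide activation of the C21 acid then closes the γ-lactone with retention at the ionisation-prone pyrrolyl carbinol, cis to the C20 methyl group from the chiral pool.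

Compound list
1 | 5-bromo-1H-pyrrole-2-carbaldehyde | O=Cc1ccc(Br)[nH]1 | starting material
2 | (4-bromobutyl)triphenylphosphonium bromide | BrCCCC[P+](c1ccccc1)(c1ccccc1)c1ccccc1.[Br-] | starting material
3 | [4-(2-bromo-5-formyl-1H-pyrrol-1-yl)butyl]triphenylphosphonium bromide | O=Cc1ccc(Br)n1CCCC[P+](c1ccccc1)(c1ccccc1)c1ccccc1.[Br-] | intermediate
4 | 3-bromo-6,7-dihydro-5H-pyrrolo[1,2-a]azepine | Brc1ccc2n1CCCC=C2 | intermediate
5 | (S)-methylsuccinic anhydride, (3S)-3-methyloxolane-2,5-dione | C[C@H]1CC(=O)OC1=O | starting material
6 | 3-lithio-6,7-dihydro-5H-pyrrolo[1,2-a]azepine | [Li]c1ccc2n1CCCC=C2 | intermediate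
7 | (2S)-4-(6,7-dihydro-5H-pyrrolo[1,2-a]azepin-3-yl)-2-methyl-4-oxobutanoic acid | O=C(C[C@H](C)C(O)=O)c1ccc2n1CCCC=C2 | intermediate
8 | citraconic anhydride, 3-methylfuran-2,5-dione | CC1=CC(=O)OC1=O | starting material
9 | propylmagnesium bromide | CCC[Mg]Br | starting material
10 | rac-5-hydroxy-3-methyl-5-propylfuran-2(5H)-one, ring tautomer of (2Z)-2-methyl-4-oxohept-2-enoic acid | CCCC1(O)OC(=O)C(C)=C1 | intermediate
11 | (2S)-4-{(9R)-9-[1-(2-hydroxy-4-methyl-5-oxo-2,5-dihydrofuran-2-yl)propyl]-6,7,8,9-tetrahydro-5H-pyrrolo[1,2-a]azepin-3-yl}-2-methyl-4-oxobutanoic acid, mixture at C10 and C11 | CCC(C1(O)OC(=O)C(C)=C1)[C@H]1CCCCn2c1ccc2C(=O)C[C@H](C)C(O)=O | intermediate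
12 | (9R,10R,11R,12S,13S,20S)-11-hydroxy lactone, lactol tautomer of 13: ring B closed, cis-fused γ-lactone C11–O–C14, OH on C11 | CC[C@H]1[C@@]2(O)OC(=O)[C@@H](C)[C@H]2c2cc(C(=O)C[C@H](C)C(O)=O)n3c2[C@@H]1CCCC3 | intermediate
13 | (9R,10R,12S,13S,20S)-11-oxo diacid: ring B ketone at C11, ethyl on C10, (S)-CH(CH3)CO2H on C12, (S)-C(=O)CH2CH(CH3)CO2H on C3 | CC[C@H]1C(=O)[C@@H]([C@H](C)C(O)=O)c2cc(C(=O)C[C@H](C)C(O)=O)n3c2[C@@H]1CCCC3 | intermediate
14 | (9R,10R,11R,12S,13S,20S)-11-hydroxy diacid, axial OH cis to the C10 ethyl group and the C12 side chain | CC[C@H]1[C@@H](O)[C@@H]([C@H](C)C(O)=O)c2cc(C(=O)C[C@H](C)C(O)=O)n3c2[C@@H]1CCCC3 | intermediate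
15 | (9R,10R,11R,12S,13S,20S)-lactone keto acid: cis-fused ring lactone closed, C3 carries (S)-C(=O)CH2CH(CH3)CO2H | CC[C@H]1[C@H]2OC(=O)[C@@H](C)[C@H]2c2cc(C(=O)C[C@H](C)C(O)=O)n3c2[C@@H]1CCCC3 | intermediate
16 | (18S)-hydroxy acid of 15 | CC[C@H]1[C@H]2OC(=O)[C@@H](C)[C@H]2c2cc([C@@H](O)C[C@H](C)C(O)=O)n3c2[C@@H]1CCCC3 | intermediate
17 | bisdehydroneotuberostemonine | CC[C@H]1[C@H]2OC(=O)[C@@H](C)[C@H]2c2cc([C@@H]3C[C@H](C)C(=O)O3)n3c2[C@@H]1CCCC3 | target

Total step count: 6. Longest linear sequence: 5 steps (1 → 4 → 7 → 13 → 15 → 17).

Steps most likely to fail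

Step 4 (proposed new method). The chiral anion has no hydrogen-bond anchor on the N-alkyl pyrrole, so facial discrimination at the C9 cation may be weak; the catalyst is defined as the enantiomer that gives the (9R) sense (both are equally available). The sequence may also stall after the first bond, because the acyl-deactivated pyrrole adds slowly to the butenolide and the lactol can drain away by loss of water. Fallback, setting out from 7 and 10 and coming back at 13: catalyst control is given up and the two bonds are made in separate, individually precedented operations. Soft enolisation of 10 (TBSOTf, Et3N) should give the bis-silyl dienol ether tert-butyldimethylsilyl (2Z,4Z)-4-[(tert-butyldimethylsilyl)oxy]-2-methylhepta-2,4-dienoate F1. Its TMSOTf-promoted Mukaiyama-type addition to the cation formed from 7 should give, after aqueous work-up, 11 together with its (9S) epimer F2. Sc(OTf)3-mediated intramolecular Friedel–Crafts conjugate addition then closes ring B to 13 and the (9S,10S,12R,13R,20S) diastereomer F3. These two differ as diastereomers through C20 and are separated by crystallisation or chromatography before step 5, at the cost of half the material.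

Step 6. Hydride transfer to the electron-rich, N-flanked 2-acylpyrrole ketone may be sluggish, and the pyrrolyl carbinol may ionise with loss of C18 configuration. Fallback, from 15 back to 16: carboxylate-directed reduction with diisopinocampheylborane (Ipc2BH), in which the C21 acid forms an acyloxyborane and hydride is delivered intramolecularly through a cyclic transition state. The enantiomer of the reagent that leads to the (S)-carbinol is used, and 16 is lactonised with EDC as in the route; no new compound is made.

Step 5. Hydride may also attack the C18 ketone, or may attack C11 axially and give the equatorial alcohol, which cannot lactonise.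

Further compounds
F1 | step 4 | tert-butyldimethylsilyl (2Z,4Z)-4-[(tert-butyldimethylsilyl)oxy]-2-methylhepta-2,4-dienoate | CC/C=C(\O[Si](C)(C)C(C)(C)C)/C=C(/C)\C(=O)O[Si](C)(C)C(C)(C)C
F2 | step 4 | (9S) epimer of 11, mixture at C10 and C11 | CCC(C1(O)OC(=O)C(C)=C1)[C@@H]1CCCCn2c1ccc2C(=O)C[C@H](C)C(O)=O
F3 | step 4 | (9S,10S,12R,13R,20S) diastereomer of 13 | CC[C@@H]1C(=O)[C@H]([C@@H](C)C(O)=O)c2cc(C(=O)C[C@H](C)C(O)=O)n3c2[C@H]1CCCC3
F0 | step 6 | none | none
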